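The earlier runs and the new flask are simulated with constants of no real substance; scatter was added.

Flask gamma reaches 1.5 h with 30.1 substrate half-lives behind it. This count n is the elapsed time over the half-life read from the fall of substrate between 6.00 min and 12.0 min. Called here the feed clock, it gives the share of substrate still to come as 0.5 raised to n.

| flask | substrate | partner | temperature | remark | time |
|---|---|---|---|---|---|
| gamma | 0.20 M | 0.30 M | 35 °C | the very flask that is asked about, followed so far |  |
| alpha | 0.13 M | 0.30 M | 41 °C | run made earlier |  |
| flask | 0.20 M | 0.300 M | 35 °C |  | 1.5 h |

- gamma (time / min: target / %, substrate / %): 6.00: 15.7, 27.3; 8.00: 20.1, 18.4; 12.0: 25.4, 6.8; 20.0: 28.9, 0.4; 30.0: 29.1, 0.8; 50.0: 29.8, 0; 80.0: 32.5, 0.3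
- alpha (time / min: target / %, substrate / %): 1.00: 6.3, 63.7; 3.00: 20.4, 25.4; 6.00: 33.0, 6.8; 8.00: 38.2, 4.4; 12.0: 43.2, 1.0; 15.0: 44.3, 2.8; 20.0: 44.7, 0.7

(standard deviation of a reading: 1 percentage point)

- red: change nothing and wait 1.5 h more
- grey: at 1.5 h raise the temperature by 15 K, then wait 1.5 h
- green: at 1.5 h take out 90% of the target then present, then wait 1.5 h
- blue: at 1.5 h add partner, 100% of the amount charged, then wait 1.5 h

- in percentages every species weighs as the substrate in it: one homo product counts as two
- target that was removed still counts
- reactions considered so far: partner -> second intermediate; substrate -> open intermediate; target <-> isomer of the product; open intermediate + second intermediate -> target; 2 open intermediate -> homo product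
- additions bring no volume worth counting

- target, in percent of the substrate first charged, at 1.5 h
- which option adds most target ("none" when 2 percentage points or less is all one gets) (red / grey / green / blue / none)
- target present, with what was taken out counted in, in percent of the substrate first charged, after red
- target present, with what was taken out counted in, in percent of the substrate first charged, after blue

My own reckoning takes the settings in turn.

Time (red): the half-life of 2.99 min is far shorter than 1.5 h, so hardly any substrate remains in flask gamma. Among the listed reactions the one that forms open intermediate starts from substrate, so target in flask gamma should stay near the mean of its last four readings, 30.1%.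

Partner (blue): partner gives second intermediate, which captures open intermediate, and with the feed clock this far on hardly any substrate is left to feed open intermediate, so blue should about equal red in flask gamma.

Temperature (grey): substrate reads as falling 1.93 times as fast in run alpha as in flask gamma, but hardly any substrate remains in flask gamma for heat to speed. Heat can act on target and isomer of the product, if that pair is under thermodynamic control. Run alpha, warmer and with less substrate, reads 44.7% at its last reading, which weakly favours a shift towards target.

Removal (green): taking out target should pull isomer of the product back, and that isomer has no column in the readings.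

So I would say about 30.1% for now, for red and for blue, and grey as the weak favourite.

The forecast says 32.5% (30% to 34.5%), 36.5% after red (30.5% to 41%), 37.5% after blue (30.5% to 44%), and grey as best. Its ground for the rise is “homo product slowly reopening to open intermediate”. It agrees with my reckoning on grey and parts from it on red and blue.

Flask gamma gives 31.1% at 1.5 h, then 31.1% after red and 31.1% after blue, while grey adds 24 percentage points and green 16 points, so grey is best.

partner → second intermediate (k = 3.34 min⁻¹, Ea = 90.0 kJ mol⁻¹); substrate → open intermediate (k = 0.220 min⁻¹, Ea = 94.0 kJ mol⁻¹); target ⇌ isomer of the product (K = 1.24, k = 0.881 min⁻¹, Ea = 92.0 kJ mol⁻¹, ΔH = −85.0 kJ mol⁻¹); open intermediate + second intermediate → target (k = 1.02 L mol⁻¹ min⁻¹, Ea = 51.0 kJ mol⁻¹); 2 open intermediate → homo product (k = 1.52 L mol⁻¹ min⁻¹, Ea = 60.0 kJ mol⁻¹); (constants at 35 °C) In flask gamma the step from substrate to open intermediate had half of its turnover behind it at 3.15 min, and at 45.0 min substrate stood at 0.00502%, with target at 31.1% and isomer of the product at 38.5%, a pair whose relaxation half-life by this step alone, 0.436 min, is far shorter than 1.5 h. In the repeat at 20 °C, scaling the clock by the factor above gives 5.80 half-lives, so 1.79% of the substrate to come; at 90.0 min that flask holds 4.83% of substrate.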